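**Retrosynthetic overview**

1. Target 24 ⇐ diol 17 by two late acylations (epoxy acid 21 on the secondary O‑3, acetate on the tertiary O‑4); 17 ⇐ enone 15 by hydrogenation, carbonate methanolysis and thermodynamic setting of C7. Eudesmane numbering is used throughout: C8 ketone, C7 CH(iPr), C10 angular‑methyl carbon, C5 ring‑fusion CH, C6 and C9 the ring B methylenes, C4/C3 the oxygenated carbons of ring A.
2. Ring B ⇐ key step, a ring‑expanding enyne metathesis: siloxyalkyne 13 (C7≡C8) is inserted into the C6=C9 double bond of the cis‑fused cyclobutene C5–C6=C9–C10 of 9, forming C6–C7 and C8–C9 at once (first as the C=C bonds of a 2‑siloxy‑1,3‑diene, then enone 15). The enabling feature is this strained four‑membered ring on ring A (about 30 kcal/mol), whose two sp2 carbons differ sterically (C6 next to tertiary C5, C9 next to quaternary C10).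
3. 9 ⇐ dienone 5: MeLi sets C4, an iodocarbonate cyclisation delivers O‑3 from O‑4 (cis‑diol as cyclic carbonate), then deiodination.
4. 5 ⇐ 3 ⇐ enantioselective [2+2] photocycloaddition of 3‑methylcyclohex‑2‑enone (ring A, C14) with acetylene (C6, C9), which sets C5 and C10 cis.
5. Ring order: ring A (starting material) → cyclobutene (temporary) → cyclic carbonate (temporary) → ring B (key step); the oxirane of the ester comes from a Sharpless epoxidation of (Z)‑2‑methylbut‑2‑en‑1‑ol.

Key step: step 7

Remarks on the chemistry:
- The SMILES is read as a cis‑fused decalin: H‑5 and C14 on one face (called β), O‑3, O‑4, C6 and C9 on the other face (α), isopropyl at C7 β; descriptors (3R,4S,5S,7R,10R) and (2S,3S) for the oxirane acid.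
- Compounds 1, 2, 10, 18 and all reagents are assumed to be commercially available.
- In step 1 the antipode of the oxazaborolidine is chosen that leads to the (1S,6R) series.

Step 1
Reactants: 1 3-methylcyclohex-2-en-1-one; 2 acetylene
Product: 3 (1S,6R)-6-methylbicyclo[4.2.0]oct-7-en-2-one
Conditions: chiral prolinol-derived B-aryl oxazaborolidine·AlBr3 (50 mol%), C2H2-saturated CH2Cl2, hν (366 nm), −75 °C
Reagents that add atoms: acetylene (2), C#C
Why: Proposed new method: the AlBr3-activated oxazaborolidine should bind the enone carbonyl, shift its absorption so that only the complex is excited at 366 nm, and shield one face of C5=C10 while the triplet enone adds to acetylene through a 1,4-biradical, so that the cyclobutene forms with C5 and C10 set by the catalyst (cis fusion is enforced by the four-membered ring) and the non-absorbing product escapes a 1,3-acyl shift; the closest known reaction types are the chiral-Lewis-acid-mediated enantioselective [2+2] photocycloaddition of cyclic enones with alkenes and the racemic enone–alkyne [2+2] photocycloaddition.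

Step 2
Reactants: 3 (1S,6R)-6-methylbicyclo[4.2.0]oct-7-en-2-one
Product: 5 (1S,6R)-6-methylbicyclo[4.2.0]octa-3,7-dien-2-one, via lithium enolate 4 (not isolated)
Conditions: LiN(iPr)2, THF, −78 °C; then PhS(Cl)=NtBu, −78 °C to rt
Reagents that add atoms: none
Why: Kinetic deprotonation at the C3 methylene (an enolate towards C5 would put a double bond at the four-ring fusion), S-attack on the sulfinimidoyl chloride and syn-elimination should give the C2=C3 enone (α,β-dehydrogenation of a ketone with a sulfinimidoyl chloride) without touching a stereocentre.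

Step 3
Reactants: 5 (1S,6R)-6-methylbicyclo[4.2.0]octa-3,7-dien-2-one
Product: 7 tert-butyl (1S,2R,6R)-2,6-dimethylbicyclo[4.2.0]octa-3,7-dien-2-yl carbonate, via lithium alkoxide 6 (not isolated)
Conditions: MeLi, Et2O, −78 °C; then Boc2O, THF, −78 to 0 °C
Reagents that add atoms: methyllithium, [Li]C; di-tert-butyl dicarbonate, CC(C)(C)OC(=O)OC(=O)OC(C)(C)C
Why: MeLi should add 1,2 to the enone from the β (exo) face, anti to the cyclobutene attached to C5 on the α face, which sets C4 with O α and C15 β, and the tertiary alkoxide is trapped in situ as its tert-butyl carbonate (organolithium 1,2-addition, then O-acylation).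

Step 4
Reactants: 7 tert-butyl (1S,2R,6R)-2,6-dimethylbicyclo[4.2.0]octa-3,7-dien-2-yl carbonate
Product: 8 iodo carbonate (cis-fused 1,3-dioxolan-2-one on O-3/O-4 both α; iodine on C2 β; cyclobutene C6=C9 retained)
Conditions: I2, MeCN, −20 °C, dark
Reagents that add atoms: iodine, II
Why: Iodonium formation on the β face of C2=C3 and 5-exo attack of the carbonate carbonyl oxygen at C3 from the α face, to which it is tied through O-4, followed by loss of the tert-butyl group as tert-butyl iodide, should give the cis-fused cyclic carbonate and so set C3–O cis to C4–O (iodocarbonate cyclisation); iodine adds to the cyclobutene only reversibly.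

Step 5
Reactants: 8 iodo carbonate
Product: 9 cyclobutene carbonate (3α,4α-cyclic carbonate of the 4β,10β-dimethyl bicyclo[4.2.0]oct-7-ene core)
Conditions: Bu3SnH, AIBN (cat.), PhH, 80 °C
Reagents that add atoms: none
Why: Radical chain deiodination at C2 (tin hydride reduction of a secondary iodide) removes the auxiliary iodine without touching a stereocentre, the carbonate or the cyclobutene.

Step 6
Reactants: 10 3-methylbut-1-yne
Product: 13 triisopropyl[(3-methylbut-1-yn-1-yl)oxy]silane, via lithium acetylide 11 (not isolated), via lithium ynolate 12 (not isolated)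
Conditions: n-BuLi, THF, −78 °C; tBuOOLi (from tBuOOH, LiN(SiMe3)2), −78 to 0 °C; then iPr3SiOSO2CF3, −78 °C
Reagents that add atoms: tert-butyl hydroperoxide, CC(C)(C)OO; triisopropylsilyl trifluoromethanesulfonate, CC(C)[Si](OS(=O)(=O)C(F)(F)F)(C(C)C)C(C)C
Why: The lithium acetylide is oxidised by lithium tert-butyl peroxide to the ynolate, which the bulky silyl triflate silylates on oxygen (known preparation of siloxyalkynes from terminal alkynes); no stereocentre is involved.

Step 7
Reactants: 9 cyclobutene carbonate; 13 triisopropyl[(3-methylbut-1-yn-1-yl)oxy]silane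
Product: 15 enone carbonate (cis-fused 8-oxo-eudesm-6-ene 3α,4α-cyclic carbonate), via siloxydiene 14 (not isolated)
Conditions: RuCl2(=CHPh)(PCy3)(H2IMes) (second-generation Grubbs catalyst, 10 mol%), 13 (3 equiv), PhMe, 60 °C, slow addition of 9; then 1 M HCl, THF, 0 °C
Reagents that add atoms: triisopropyl[(3-methylbut-1-yn-1-yl)oxy]silane (13), CC(C)C#CO[Si](C(C)C)(C(C)C)C(C)C
Why: Proposed new method: the ruthenium alkylidene should open the strained cyclobutene so that Ru sits on C6 (next to tertiary C5) and not on C9 (next to quaternary C10); this alkylidene should add to 13 with its carbon on the isopropyl-bearing alkyne carbon (C7) and Ru on the oxygen-bearing carbon (C8), as heteroatom-substituted π bonds do when they give Fischer-type carbenes. Ring-closing metathesis of the resulting siloxy vinylcarbene onto the pendant C9 alkene then closes ring B, the four-membered ring being expanded to a six-membered 2-siloxy-1,3-diene with return of the benzylidene, so that no ethylene is lost. The closest known reaction types are the ring expansion of cycloalkenes and 1,5-dienes with alkynes to 1,3-cycloalkadienes by tandem ring-opening/enyne metathesis, and the ring-closing enyne metathesis of siloxyalkynes. No stereocentre is formed: C5 and C10 are carried through, so the cis fusion of the cyclobutene becomes the cis decalin fusion, and C7 is set in step 9. The selectivity needed is regiochemical (C6 to C7, C9 to C8); it should be secured by the steric difference between the two cyclobutene carbons and by the O/alkyl polarisation of 13, while oligomerisation of 9 is held back by its slow addition to excess 13. Dilute acid then protonates C9 of siloxydiene 14 and releases the conjugated enone.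

Step 8
Reactants: 15 enone carbonate
Product: 16 ketone carbonate (cis-fused 8-oxo-eudesmane 3α,4α-cyclic carbonate; drawn as the 7β-isopropyl epimer)
Conditions: H2 (1 atm), Pd/C, EtOAc, rt
Reagents that add atoms: none
Why: Heterogeneous hydrogenation should reduce only the C6=C7 enone double bond (ketone and carbonate are inert); the C7 centre formed here is α to the ketone and either epimer converges in step 9.

Step 9
Reactants: 16 ketone carbonate
Product: 17 (3R,4S,5S,7R,10R)-3,4-dihydroxyeudesman-8-one (cis-fused)
Conditions: K2CO3, MeOH, rt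
Reagents that add atoms: none
Why: Carbonate transesterification releases the cis-3,4-diol, and reversible enolisation towards C7 should settle the isopropyl group in the equatorial β position of the cis-decalin conformer that avoids the 1,3-diaxial C14/C15 pair (thermodynamic epimerisation α to a ketone); C5 and C10 cannot enolise.

Step 10
Reactants: 18 angelic acid [(Z)-2-methylbut-2-enoic acid]
Product: 19 (Z)-2-methylbut-2-en-1-ol
Conditions: LiAlH4, Et2O, 0 °C
Reagents that add atoms: none
Why: Hydride reduction of the carboxylic acid gives the allylic alcohol with the Z double bond retained.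

Step 11
Reactants: 19 (Z)-2-methylbut-2-en-1-ol
Product: 20 [(2R,3S)-2,3-dimethyloxiran-2-yl]methanol
Conditions: Ti(OiPr)4, D-(−)-diethyl tartrate, tBuOOH, 4 Å MS, CH2Cl2, −20 °C
Reagents that add atoms: tert-butyl hydroperoxide, CC(C)(C)OO
Why: Sharpless asymmetric epoxidation: with D-(−)-diethyl tartrate the titanium–tartrate complex should deliver oxygen to the face of the Z-allylic alcohol that gives the (2R,3S)-epoxy alcohol, the cis relation of CH2OH and the C3 methyl being inherited from the Z alkene.

Step 12
Reactants: 20 [(2R,3S)-2,3-dimethyloxiran-2-yl]methanol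
Product: 21 (2S,3S)-2,3-dimethyloxirane-2-carboxylic acid
Conditions: RuCl3 (cat.), NaIO4, CCl4/MeCN/H2O, rt
Reagents that add atoms: sodium periodate, [Na+].[O-]I(=O)(=O)=O; water, O
Why: RuO4 generated in situ oxidises the primary alcohol to the acid without opening the epoxide (ruthenium-catalysed periodate oxidation); the stereocentres are untouched and only the descriptor at C2 changes.

Step 13
Reactants: 17 (3R,4S,5S,7R,10R)-3,4-dihydroxyeudesman-8-one; 21 (2S,3S)-2,3-dimethyloxirane-2-carboxylic acid
Product: 23 (3R,4S,5S,7R,10R)-4-hydroxy-8-oxoeudesman-3-yl (2S,3S)-2,3-dimethyloxirane-2-carboxylate, via mixed anhydride 22 (not isolated)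
Conditions: 2,4,6-Cl3C6H2COCl, Et3N, THF, rt; then 17, DMAP, PhMe, rt
Reagents that add atoms: (2S,3S)-2,3-dimethyloxirane-2-carboxylic acid (21), OC(=O)[C@@]1(C)O[C@H]1C
Why: Yamaguchi esterification: the mixed anhydride should acylate the secondary, equatorial 3-OH in preference to the tertiary, axial 4-OH, and neither the quaternary α-carbon of the acid nor a ring stereocentre can epimerise.

Step 14
Reactants: 23 (3R,4S,5S,7R,10R)-4-hydroxy-8-oxoeudesman-3-yl (2S,3S)-2,3-dimethyloxirane-2-carboxylate
Product: 24 (3R,4S,5S,7R,10R)-4-acetoxy-8-oxoeudesman-3-yl (2S,3S)-2,3-dimethyloxirane-2-carboxylate (CNP0221066.1)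
Conditions: Ac2O, DMAP, Et3N, CH2Cl2, 40 °C
Reagents that add atoms: acetic anhydride, CC(=O)OC(C)=O
Why: DMAP-catalysed acyl transfer should acetylate the only free hydroxyl, the tertiary 4-OH, under conditions that leave the epoxide, the ester and the equilibrated C7 centre unchanged.

**Compound list**

1 | 3-methylcyclohex-2-en-1-one | CC1=CC(=O)CCC1 | starting material
2 | acetylene | C#C | starting material
3 | (1S,6R)-6-methylbicyclo[4.2.0]oct-7-en-2-one | O=C1CCC[C@]2(C)C=C[C@@H]21 | intermediate
4 | lithium (1S,6R)-6-methylbicyclo[4.2.0]octa-2,7-dien-2-olate (not isolated) | [Li+].[O-]C1=CCC[C@]2(C)C=C[C@@H]21 | intermediate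
5 | (1S,6R)-6-methylbicyclo[4.2.0]octa-3,7-dien-2-one | O=C1C=CC[C@]2(C)C=C[C@@H]21 | intermediate
6 | lithium (1S,2R,6R)-2,6-dimethylbicyclo[4.2.0]octa-3,7-dien-2-olate (not isolated) | [Li+].[O-][C@]1(C)C=CC[C@]2(C)C=C[C@@H]21 | intermediate
7 | tert-butyl (1S,2R,6R)-2,6-dimethylbicyclo[4.2.0]octa-3,7-dien-2-yl carbonate | CC(C)(C)OC(=O)O[C@]1(C)C=CC[C@]2(C)C=C[C@@H]21 | intermediate
8 | iodo carbonate: 3α,4α-cyclic carbonate, 2β-iodo, cyclobutene C6=C9 | O=C1O[C@]2(C)[C@H](O1)[C@@H](I)C[C@]3(C)C=C[C@@H]32 | intermediate
9 | cyclobutene carbonate: 3α,4α-cyclic carbonate, cyclobutene C6=C9 | O=C1O[C@]2(C)[C@H](O1)CC[C@]3(C)C=C[C@@H]32 | intermediate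
10 | 3-methylbut-1-yne | CC(C)C#C | starting material
11 | lithium 3-methylbut-1-yn-1-ide (not isolated) | [Li+].CC(C)C#[C-] | intermediate
12 | lithium 3-methylbut-1-yn-1-olate (not isolated) | [Li+].CC(C)C#C[O-] | intermediate
13 | triisopropyl[(3-methylbut-1-yn-1-yl)oxy]silane | CC(C)C#CO[Si](C(C)C)(C(C)C)C(C)C | intermediate
14 | siloxydiene: ring B C6=C7(iPr)–C8(OSi(iPr)3)=C9, 3α,4α-cyclic carbonate (not isolated) | O=C1O[C@]2(C)[C@H](O1)CC[C@]3(C)C=C(O[Si](C(C)C)(C(C)C)C(C)C)C(C(C)C)=C[C@@H]32 | intermediate
15 | enone carbonate: cis-fused 8-oxo-eudesm-6-ene 3α,4α-cyclic carbonate | O=C1O[C@]2(C)[C@H](O1)CC[C@]3(C)CC(=O)C(C(C)C)=C[C@@H]32 | intermediate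
16 | ketone carbonate: cis-fused 8-oxo-eudesmane 3α,4α-cyclic carbonate, 7β-isopropyl as drawn | O=C1O[C@]2(C)[C@H](O1)CC[C@]3(C)CC(=O)[C@@H](C(C)C)C[C@@H]32 | intermediate
17 | (3R,4S,5S,7R,10R)-3,4-dihydroxyeudesman-8-one | O[C@]1(C)[C@H](O)CC[C@]2(C)CC(=O)[C@@H](C(C)C)C[C@@H]21 | intermediate
18 | angelic acid, (Z)-2-methylbut-2-enoic acid | C/C=C(/C)C(=O)O | starting material
19 | (Z)-2-methylbut-2-en-1-ol | C/C=C(/C)CO | intermediate
20 | [(2R,3S)-2,3-dimethyloxiran-2-yl]methanol | OC[C@@]1(C)O[C@H]1C | intermediate
21 | (2S,3S)-2,3-dimethyloxirane-2-carboxylic acid | OC(=O)[C@@]1(C)O[C@H]1C | intermediate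
22 | (2S,3S)-2,3-dimethyloxirane-2-carboxylic 2,4,6-trichlorobenzoic anhydride (not isolated) | O=C(OC(=O)[C@@]1(C)O[C@H]1C)c1c(Cl)cc(Cl)cc1Cl | intermediate
23 | (3R,4S,5S,7R,10R)-4-hydroxy-8-oxoeudesman-3-yl (2S,3S)-2,3-dimethyloxirane-2-carboxylate | O[C@]1(C)[C@H](OC(=O)[C@@]2(C)O[C@H]2C)CC[C@]2(C)CC(=O)[C@@H](C(C)C)C[C@@H]21 | intermediate
24 | (3R,4S,5S,7R,10R)-4-acetoxy-8-oxoeudesman-3-yl (2S,3S)-2,3-dimethyloxirane-2-carboxylate | CC(=O)O[C@]1(C)[C@H](OC(=O)[C@@]2(C)O[C@H]2C)CC[C@]2(C)CC(=O)[C@@H](C(C)C)C[C@@H]21 | target

**Step count:** 14 steps in total. Longest linear sequence: 10 steps (1, 2, 3, 4, 5, 7, 8, 9, 13, 14).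

**Steps most likely to fail**

1. Step 7 (Proposed new method). What may go wrong: ring-opening oligomerisation of the cyclobutene, or alkyne insertion with the opposite orientation (or opening that leaves Ru on C9), which would give the regioisomeric diene. Fallback with known chemistry, from 9 back to 15: ozonolysis of the cyclobutene with NaBH4 work-up would give the seco-diol F1. The less hindered C6 hydroxyl would be silylated (tBuMe2SiCl, imidazole) to the mono-silyl ether F2, and an Appel iodination (I2, PPh3, imidazole, PhMe, 80 °C) of the neopentyl C9 hydroxyl would give the iodide F3. A nickel-catalysed reductive acylation with 3-methylbutanoyl chloride (NiCl2(dme), 4,4′-di-tert-butyl-2,2′-bipyridine, Mn powder, DMA) would form C8–C9 in the silyl ketone F4. HF·pyridine would then free the keto alcohol F5 and DMP would oxidise it to the keto aldehyde F6. An intramolecular aldol condensation (piperidinium acetate) of the C7 enolate onto the C6 aldehyde would close ring B and return enone 15.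

2. Step 1 (Proposed new method). What may go wrong: poor face discrimination or Lewis acid deactivation in the presence of acetylene, or a secondary photoreaction of the β,γ-unsaturated ketone. Fallback with known chemistry, from 1 and 2 back to 3: uncatalysed irradiation of 1 in acetylene-saturated solvent through a long-pass filter at partial conversion (the known enone–alkyne photocycloaddition) would give the racemic ketone F7, which would be resolved by preparative chromatography on a chiral stationary phase to give 3.

3. Step 4. What may go wrong: 6-endo closure to the bridged carbonate, ionisation of the tertiary allylic carbonate, or irreversible addition of iodine to the cyclobutene. Fallback from 5 back to 9, replacing steps 3 to 5: MeLi addition with aqueous work-up would give the tertiary allylic alcohol F8. Hydroxyl-directed epoxidation (VO(acac)2, tBuOOH) would give the syn-epoxy alcohol F9. Hydride opening at the distal carbon C2 (LiBH4, Ti(OiPr)4) would give the cis-diol F10, and 1,1′-carbonyldiimidazole would close the cyclic carbonate 9.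

**Further compounds**

F1 | step 7 | seco-diol: 3α,4α-cyclic carbonate with CH2OH on C5 and CH2OH on C10 | O=C1O[C@]2(C)[C@H](O1)CC[C@](C)(CO)[C@@H]2CO
F2 | step 7 | mono-silyl ether: as F1 with the C6 hydroxyl as tert-butyldimethylsilyl ether | O=C1O[C@]2(C)[C@H](O1)CC[C@](C)(CO)[C@@H]2CO[Si](C)(C)C(C)(C)C
F3 | step 7 | iodide: as F2 with iodine on C9 | O=C1O[C@]2(C)[C@H](O1)CC[C@](C)(CI)[C@@H]2CO[Si](C)(C)C(C)(C)C
F4 | step 7 | silyl ketone: as F2 with CH2C(=O)CH2CH(CH3)2 on C10 | O=C1O[C@]2(C)[C@H](O1)CC[C@](C)(CC(=O)CC(C)C)[C@@H]2CO[Si](C)(C)C(C)(C)C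
F5 | step 7 | keto alcohol: F4 without the silyl group | O=C1O[C@]2(C)[C@H](O1)CC[C@](C)(CC(=O)CC(C)C)[C@@H]2CO
F6 | step 7 | keto aldehyde: C6 aldehyde of F5 | O=C1O[C@]2(C)[C@H](O1)CC[C@](C)(CC(=O)CC(C)C)[C@@H]2C=O
F7 | step 1 | racemic cis-6-methylbicyclo[4.2.0]oct-7-en-2-one | O=C1CCCC2(C)C=CC21
F8 | step 4 | (1S,2R,6R)-2,6-dimethylbicyclo[4.2.0]octa-3,7-dien-2-ol | O[C@]1(C)C=CC[C@]2(C)C=C[C@@H]21
F9 | step 4 | syn-epoxy alcohol: 2α,3α-epoxide of F8 | O[C@]1(C)[C@@H]3O[C@@H]3C[C@]2(C)C=C[C@@H]21
F10 | step 4 | cis-diol: 3α,4α-dihydroxy-4β,10β-dimethyl cyclobutene | O[C@]1(C)[C@H](O)CC[C@]2(C)C=C[C@@H]21
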